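**Retrosynthetic overview**

1. The last bond made is the central CH2–CH2 bond (C11–C11'), by mixed Kolbe electrolysis of two C12 acids (18 right, 32 left). Both acids come from one chiral-pool terpene, andrographolide: its ring B (C5, C9, C10 as found; C8 adjustable) is each cyclohexane of the target, C11 is each linker carbon, and C1–C4 become each oxepane.
2. One ozonolysis cuts C8=C17 and C12=C13. The C8 ketone is the branch point: equatorial MeMgBr attack gives the axial carbinol (left); methylenation, equatorial epoxidation and hydride opening give the equatorial carbinol (right).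
3. Ring A is then cut out and sewn back with one more oxygen: Grob fragmentation (C3–C4), ozonolysis/Criegee rearrangement (C5–C4 becomes C5–O with retention), Petasis methylenation to the C5 isopropenyl ether, and closure of the C3–C4 bond by carbene-catalysed hydroacylation, which gives the 2,2-dimethyloxepan-3-one directly.
4. Enabling feature: in the oxepanone ring (O, C4, C3, C2, C1, C10, C5) the ketone C3 sits next to the ether carbon C4. C4 is therefore a latent oxocarbenium ion (C5–O–C(CH3)=CH2) and C3 an acyl anion (aldehyde plus carbene), both anchored on the chair at the equatorial C5–O bond and the quaternary C10.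
5. Ring order: two cyclohexanes from the pool, right oxepanone (step 11), left oxepanone (step 22, then catalyst-controlled reduction to the 3S alcohol), union last (step 27).

Key step: step 11

Remark: the ent-labdane numbering of andrographolide (C1–C12, C17–C20) is kept for both halves; "right" is the ketone half, "left" the alcohol half, and left-half positions in 33 carry a prime. Natural andrographolide has the C5, C9 and C10 configuration of both cyclohexane rings of the target.

**Route**

Step 1
Reactants: 1 andrographolide
Product: 3 keto acetal (3,19-dihydroxy-12,12-dimethoxy-13,14,15,16,17-pentanor-ent-labdan-8-one; C3/C4/C5/C9/C10 as in 1), via keto aldehyde 2 (not isolated)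
Conditions: O3, CH2Cl2/MeOH (1:1), −78 °C; Me2S, −78 °C to rt; then PPTS (10 mol %), 3 Å MS, rt
Reagents that add atoms: ozone [O-][O+]=O (C8 ketone oxygen); methanol CO (two OCH3 groups)
Why: Ozonolysis with reductive work-up cleaves both the exocyclic C8=C17 bond and the C12=C13 enoate bond, and under mild acid only the unhindered C12 aldehyde, not the hindered C8 ketone, is converted into its dimethyl acetal; the C9 side chain stays equatorial, the stable epimer next to the ketone.

Step 2
Reactants: 3 keto acetal
Product: 4 exocyclic alkene (12,12-dimethoxy-13,14,15,16-tetranor-ent-labd-8(17)-ene-3,19-diol)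
Conditions: Ph3PCH3Br, KOtBu (excess), THF/toluene, 0 to 70 °C
Reagents that add atoms: methyltriphenylphosphonium bromide C[P+](c1ccccc1)(c1ccccc1)c1ccccc1.[Br-] (the CH2 group)
Why: Wittig methylenation returns the C8 methylene, now without the side chain, so that the right-half carbinol can be built with an equatorial C–O bond; the free diol only binds extra base.

Step 3
Reactants: 4 exocyclic alkene
Product: 5 right epoxide (8,17-epoxide; oxygen equatorial; CH2 axial on the side of the C10 methyl)
Conditions: mCPBA, NaHCO3, CH2Cl2, 0 °C
Reagents that add atoms: mCPBA OOC(=O)c1cccc(Cl)c1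
Why: Prilezhaev epoxidation should occur from the equatorial face because the axial C10 methyl blocks the axial approach to C8, which sets C8 with the new C–O bond equatorial.

Step 4
Reactants: 5 right epoxide
Product: 6 right triol (3,8,19-triol; 8-OH equatorial; 8-CH3 axial)
Conditions: LiAlH4, THF, 0 to 50 °C
Reagents that add atoms: none
Why: Hydride opens the epoxide at its primary carbon (SN2), which leaves the equatorial tertiary C8–OH and the axial C8 methyl of the right half; the acetal is inert.

Step 5
Reactants: 6 right triol
Product: 7 right tosylate (19-O-tosylate; 3-OH and 8-OH free)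
Conditions: TsCl, pyridine, DMAP (cat.), CH2Cl2, 0 °C to rt
Reagents that add atoms: tosyl chloride Cc1ccc(cc1)S(Cl)(=O)=O
Why: Sulfonylation is selective for the only primary hydroxyl (C19) over the secondary C3–OH and the tertiary C8–OH.

Step 6
Reactants: 7 right tosylate
Product: 9 right seco alcohol (ring A opened: C10 carries CH2CH2CH2OH; C5 carries isopropenyl), via right seco aldehyde 8 (not isolated)
Conditions: KOtBu, THF/tBuOH, 0 °C to rt; then NaBH4, MeOH, 0 °C
Reagents that add atoms: none
Why: Grob fragmentation of the 1,3-diol monotosylate: the C3 alkoxide expels tosylate through the C3–C4 bond (the neopentyl C19 disfavours the competing oxetane closure), and the aldehyde is reduced in the same flask before it can enolise or condense.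

Step 7
Reactants: 9 right seco alcohol
Product: 10 right silyl ether (C3–OSiEt3; 8-OH free)
Conditions: TESCl, imidazole, CH2Cl2, 0 °C
Reagents that add atoms: chlorotriethylsilane CC[Si](Cl)(CC)CC
Why: The primary alcohol is silylated selectively; the hindered tertiary C8–OH stays free.

Step 8
Reactants: 10 right silyl ether
Product: 12 right C5 acetate (C5–OAc in place of the isopropenyl group; C5 configuration retained), via right methoxy hydroperoxide 11 (not isolated)
Conditions: O3, CH2Cl2/MeOH (5:1), NaHCO3, −78 °C; then Ac2O, Et3N, DMAP (cat.), 0 °C to rt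
Reagents that add atoms: ozone [O-][O+]=O (C5–O oxygen); methanol CO (carbonyl oxygen of the new acetate)
Why: Ozonolysis in methanol traps the carbonyl oxide as the methoxy hydroperoxide, whose peracetate undergoes Criegee rearrangement with migration of C5 from carbon to oxygen with retention, so C5–C4 is replaced by C5–O without touching the stereocentre.

Step 9
Reactants: 12 right C5 acetate
Product: 13 right isopropenyl ether (C5–O–C(CH3)=CH2)
Conditions: Cp2TiMe2 (4 equiv), toluene/THF, 65 °C, dark
Reagents that add atoms: dimethyltitanocene C[Ti](C)(C1C=CC=C1)C1C=CC=C1 (the CH2 group)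
Why: Petasis methylenation converts the only ester in the molecule into the enol ether under neutral conditions that acetal and silyl ether tolerate; the excess of reagent covers the free tertiary alcohol.

Step 10
Reactants: 13 right isopropenyl ether
Product: 14 right aldehyde (C3 aldehyde on the C10 side chain; C5 isopropenyl ether)
Conditions: (COCl)2, DMSO, CH2Cl2, −78 to −40 °C; Et3N, −78 °C to rt
Reagents that add atoms: none
Why: Under Swern conditions a primary triethylsilyl ether is cleaved and oxidised directly to the aldehyde, while the tertiary alcohol, the acetal and the enol ether (kept cold and then basic) are left alone.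

Step 11
Reactants: 14 right aldehyde
Product: 15 right oxepanone (2,2-dimethyloxepan-3-one trans-fused to the cyclohexane at C5/C10; 8-OH free)
Conditions: 2-mesityl-6,7-dihydro-5H-pyrrolo[2,1-c][1,2,4]triazol-2-ium chloride (20 mol %), DBU (20 mol %), toluene, 4 Å MS, 90 °C, 0.02 M
Reagents that add atoms: none
Why: Proposed new method: the carbene adds to the C3 aldehyde to give the Breslow enaminol (an acyl anion equivalent), whose O–H proton passes to the terminal CH2 of the isopropenyl ether while its carbon attacks C4, in effect the capture of the oxocarbenium ion C5–O(+)=C4(CH3)2 by the acyl anion, and loss of the carbene from the adduct gives the ketone. The closest known reaction type is the carbene-catalysed intramolecular hydroacylation of aryl enol ethers to 2,2-disubstituted benzofuran-3-ones and of unactivated alkenes to chromanones; the extension here is to an aliphatic aldehyde and a seven-membered ring. The oxepanone closes in a 7-exo-trig mode with respect to the enol ether C=C (attack at the oxygen-bearing carbon, CH2 left outside the ring as the second methyl group). No stereocentre is created (C4 becomes the gem-dimethyl carbon), and C5 and C10 are not touched. The step needs Markovnikov C–C bond formation and intramolecular capture ahead of aldehyde self-condensation: the ether oxygen confines the positive charge to C4, and the equatorial C5–O bond and the C10 side chain, gauche on the chair and held by the quaternary C10, put C3 within reach of C4; high dilution and dry, acid-free conditions protect the enol ether.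

Step 12
Reactants: 15 right oxepanone
Product: 16 right acetoxy oxepanone (8-OAc equatorial)
Conditions: Ac2O, Et3N, DMAP (1 equiv), ClCH2CH2Cl, 60 °C
Reagents that add atoms: acetic anhydride CC(=O)OC(C)=O
Why: Nucleophilic catalysis by DMAP at raised temperature acylates the tertiary alcohol; Lewis acid catalysts are avoided because of the dimethyl acetal.

Step 13
Reactants: 16 right acetoxy oxepanone
Product: 17 right C12 aldehyde
Conditions: TsOH·H2O (cat.), acetone/H2O (10:1), rt
Reagents that add atoms: water O (aldehyde oxygen)
Why: Mild aqueous acid hydrolyses the acetal; with C8–OH acetylated no lactol can form, and tertiary acetate and ketone are stable.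

Step 14
Reactants: 17 right C12 aldehyde
Product: 18 right acid (C12 carboxylic acid; 8-OAc; C3 ketone)
Conditions: NaClO2, NaH2PO4, 2-methyl-2-butene, tBuOH/H2O, rt
Reagents that add atoms: sodium chlorite [Na+].[O-]Cl=O
Why: Pinnick oxidation converts the aldehyde into the acid without touching ketone or acetate.

Step 15
Reactants: 3 keto acetal
Product: 19 left triol (3,8,19-triol; 8-OH axial on the side of the C10 methyl; 8-CH3 equatorial)
Conditions: MeMgBr (5 equiv), THF, −40 to 0 °C
Reagents that add atoms: methylmagnesium bromide C[Mg]Br
Why: 1,2-Addition of the Grignard reagent should occur from the equatorial side because the axial C10 methyl blocks the axial trajectory, which gives the axial tertiary alcohol and the equatorial methyl of the left half.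

Step 16
Reactants: 19 left triol
Product: 20 left tosylate (19-O-tosylate)
Conditions: TsCl, pyridine, DMAP (cat.), CH2Cl2, 0 °C to rt
Reagents that add atoms: tosyl chloride Cc1ccc(cc1)S(Cl)(=O)=O
Why: As in step 5, only the primary C19 hydroxyl is sulfonylated.

Step 17
Reactants: 20 left tosylate
Product: 22 left seco alcohol (C10 carries CH2CH2CH2OH; C5 carries isopropenyl), via left seco aldehyde 21 (not isolated)
Conditions: KOtBu, THF/tBuOH, 0 °C to rt; then NaBH4, MeOH, 0 °C
Reagents that add atoms: none
Why: Grob fragmentation through the C3–C4 bond as in step 6, with reduction of the aldehyde in the same flask.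

Step 18
Reactants: 22 left seco alcohol
Product: 23 left silyl ether (C3–OSiEt3; 8-OH free)
Conditions: TESCl, imidazole, CH2Cl2, 0 °C
Reagents that add atoms: chlorotriethylsilane CC[Si](Cl)(CC)CC
Why: Selective silylation of the primary alcohol beside the axial tertiary C8–OH.

Step 19
Reactants: 23 left silyl ether
Product: 25 left C5 acetate (C5 configuration retained), via left methoxy hydroperoxide 24 (not isolated)
Conditions: O3, CH2Cl2/MeOH (5:1), NaHCO3, −78 °C; then Ac2O, Et3N, DMAP (cat.), 0 °C to rt
Reagents that add atoms: ozone [O-][O+]=O (C5–O oxygen); methanol CO (carbonyl oxygen of the new acetate)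
Why: Ozonolysis followed by Criegee rearrangement of the peracetate, with migration of C5 to oxygen with retention, as in step 8.

Step 20
Reactants: 25 left C5 acetate
Product: 26 left isopropenyl ether
Conditions: Cp2TiMe2 (4 equiv), toluene/THF, 65 °C, dark
Reagents that add atoms: dimethyltitanocene C[Ti](C)(C1C=CC=C1)C1C=CC=C1 (the CH2 group)
Why: Petasis methylenation of the only ester, as in step 9.

Step 21
Reactants: 26 left isopropenyl ether
Product: 27 left aldehyde
Conditions: (COCl)2, DMSO, CH2Cl2, −78 to −40 °C; Et3N, −78 °C to rt
Reagents that add atoms: none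
Why: Direct Swern oxidation of the primary triethylsilyl ether to the aldehyde, as in step 10.

Step 22
Reactants: 27 left aldehyde
Product: 28 left oxepanone (2,2-dimethyloxepan-3-one trans-fused at C5/C10; 8-OH axial and free)
Conditions: 2-mesityl-6,7-dihydro-5H-pyrrolo[2,1-c][1,2,4]triazol-2-ium chloride (20 mol %), DBU (20 mol %), toluene, 4 Å MS, 90 °C, 0.02 M
Reagents that add atoms: none
Why: Proposed new method: as in step 11, the Breslow enaminol formed from the C3 aldehyde and the carbene attacks C4 of the isopropenyl ether as its CH2 terminus is protonated (acyl anion onto oxocarbenium ion), the closest known reaction type being the carbene-catalysed intramolecular hydroacylation of aryl enol ethers to benzofuran-3-ones; the closure is 7-exo-trig and creates no stereocentre.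

Step 23
Reactants: 28 left oxepanone
Product: 29 left acetoxy oxepanone (8-OAc axial)
Conditions: Ac2O, Et3N, DMAP (1 equiv), ClCH2CH2Cl, 60 °C
Reagents that add atoms: acetic anhydride CC(=O)OC(C)=O
Why: DMAP-catalysed acylation of the tertiary alcohol while C3 is still a ketone, so that no secondary hydroxyl competes.

Step 24
Reactants: 29 left acetoxy oxepanone
Product: 30 left hydroxy oxepane ((3S)-alcohol; OH on the face opposite the C10 methyl)
Conditions: (R)-2-methyl-CBS-oxazaborolidine (20 mol %), BH3·SMe2, THF, −20 °C
Reagents that add atoms: none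
Why: Corey–Bakshi–Shibata reduction: with the quaternary C4 as the large and the C2 methylene as the small substituent, the (R)-catalyst should deliver hydride to give the (3S)-alcohol under catalyst control; acetate and acetal are inert to borane at this temperature.

Step 25
Reactants: 30 left hydroxy oxepane
Product: 31 left C12 aldehyde
Conditions: TsOH·H2O (cat.), acetone/H2O (10:1), rt
Reagents that add atoms: water O (aldehyde oxygen)
Why: Acetal hydrolysis under mild acid, as in step 13; the acetylated C8 oxygen cannot form a lactol.

Step 26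
Reactants: 31 left C12 aldehyde
Product: 32 left acid (C12 carboxylic acid; 8-OAc axial; 3S-OH)
Conditions: NaClO2, NaH2PO4, 2-methyl-2-butene, tBuOH/H2O, rt
Reagents that add atoms: sodium chlorite [Na+].[O-]Cl=O
Why: Pinnick oxidation is selective for the aldehyde and leaves the hindered secondary alcohol alone.

Step 27
Reactants: 18 right acid; 32 left acid
Product: 33 target CNP0298533.1
Conditions: Pt anode, Pt cathode, undivided cell, KOH (0.1 equiv), MeOH/pyridine (4:1), 45 °C, constant current (0.25 A cm−2), 18:32 = 1:1
Reagents that add atoms: none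
Why: Mixed Kolbe electrolysis: anodic decarboxylation gives the two primary C11 radicals, which combine at the electrode to the C11–C11' bond without touching any stereocentre; the cross product is expected beside the two symmetric dimers, which differ in polarity (diol, keto alcohol, diketone) and should be separable.

**Compound list**

1 | andrographolide | O=C3OC[C@@H](O)/C3=C\C[C@H]1[C@]2(C)CC[C@@H](O)[C@@](C)(CO)[C@H]2CCC1=C | starting material
2 | keto aldehyde: 3,19-dihydroxy-8-oxo-13,14,15,16,17-pentanor-ent-labdan-12-al | O=CC[C@H]1[C@]2(C)CC[C@@H](O)[C@@](C)(CO)[C@H]2CCC1=O | intermediate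
3 | keto acetal: 3,19-dihydroxy-12,12-dimethoxy-13,14,15,16,17-pentanor-ent-labdan-8-one | COC(OC)C[C@H]1[C@]2(C)CC[C@@H](O)[C@@](C)(CO)[C@H]2CCC1=O | intermediate
4 | exocyclic alkene: 12,12-dimethoxy-13,14,15,16-tetranor-ent-labd-8(17)-ene-3,19-diol | COC(OC)C[C@H]1[C@]2(C)CC[C@@H](O)[C@@](C)(CO)[C@H]2CCC1=C | intermediate
5 | right epoxide: 8,17-epoxide of 4, oxygen equatorial, CH2 axial (syn to the C10 methyl) | COC(OC)C[C@H]1[C@]2(C)CC[C@@H](O)[C@@](C)(CO)[C@H]2CC[C@]1(C3)O3 | intermediate
6 | right triol: 12,12-dimethoxy-tetranor-ent-labdane-3,8,19-triol, 8-OH equatorial, 8-CH3 axial | COC(OC)C[C@H]1[C@]2(C)CC[C@@H](O)[C@@](C)(CO)[C@H]2CC[C@]1(C)O | intermediate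
7 | right tosylate: 19-O-tosylate of 6 | COC(OC)C[C@H]1[C@]2(C)CC[C@@H](O)[C@@](C)(COS(=O)(=O)c3ccc(C)cc3)[C@H]2CC[C@]1(C)O | intermediate
8 | right seco aldehyde: 3,4-seco, C10 carries CH2CH2CHO, C5 carries isopropenyl | COC(OC)C[C@H]1[C@](C)(CCC=O)[C@@H](C(C)=C)CC[C@]1(C)O | intermediate
9 | right seco alcohol: C10 carries CH2CH2CH2OH, C5 carries isopropenyl | COC(OC)C[C@H]1[C@](C)(CCCO)[C@@H](C(C)=C)CC[C@]1(C)O | intermediate
10 | right silyl ether: C3 triethylsilyl ether of 9 | COC(OC)C[C@H]1[C@](C)(CCCO[Si](CC)(CC)CC)[C@@H](C(C)=C)CC[C@]1(C)O | intermediate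
11 | right methoxy hydroperoxide: C5–C(CH3)(OCH3)OOH | COC(OC)C[C@H]1[C@](C)(CCCO[Si](CC)(CC)CC)[C@@H](C(C)(OC)OO)CC[C@]1(C)O | intermediate
12 | right C5 acetate: C5–OAc, configuration at C5 retained | COC(OC)C[C@H]1[C@](C)(CCCO[Si](CC)(CC)CC)[C@@H](OC(C)=O)CC[C@]1(C)O | intermediate
13 | right isopropenyl ether: C5–O–C(CH3)=CH2 | COC(OC)C[C@H]1[C@](C)(CCCO[Si](CC)(CC)CC)[C@@H](OC(C)=C)CC[C@]1(C)O | intermediate
14 | right aldehyde: C3 aldehyde, C5 isopropenyl ether, 8-OH equatorial | COC(OC)C[C@H]1[C@](C)(CCC=O)[C@@H](OC(C)=C)CC[C@]1(C)O | intermediate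
15 | right oxepanone: trans-fused 2,2-dimethyloxepan-3-one, 8-OH equatorial, C12 dimethyl acetal | COC(OC)C[C@H]1[C@]2(C)CCC(=O)C(C)(C)O[C@H]2CC[C@]1(C)O | intermediate
16 | right acetoxy oxepanone: 8-acetate of 15 | COC(OC)C[C@H]1[C@]2(C)CCC(=O)C(C)(C)O[C@H]2CC[C@]1(C)OC(C)=O | intermediate
17 | right C12 aldehyde | O=CC[C@H]1[C@]2(C)CCC(=O)C(C)(C)O[C@H]2CC[C@]1(C)OC(C)=O | intermediate
18 | right acid: C12 carboxylic acid, C3 ketone, 8-OAc equatorial | OC(=O)C[C@H]1[C@]2(C)CCC(=O)C(C)(C)O[C@H]2CC[C@]1(C)OC(C)=O | intermediate
19 | left triol: 8-epimer of 6, 8-OH axial (syn to the C10 methyl), 8-CH3 equatorial | COC(OC)C[C@H]1[C@]2(C)CC[C@@H](O)[C@@](C)(CO)[C@H]2CC[C@@]1(C)O | intermediate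
20 | left tosylate: 19-O-tosylate of 19 | COC(OC)C[C@H]1[C@]2(C)CC[C@@H](O)[C@@](C)(COS(=O)(=O)c3ccc(C)cc3)[C@H]2CC[C@@]1(C)O | intermediate
21 | left seco aldehyde | COC(OC)C[C@H]1[C@](C)(CCC=O)[C@@H](C(C)=C)CC[C@@]1(C)O | intermediate
22 | left seco alcohol | COC(OC)C[C@H]1[C@](C)(CCCO)[C@@H](C(C)=C)CC[C@@]1(C)O | intermediate
23 | left silyl ether | COC(OC)C[C@H]1[C@](C)(CCCO[Si](CC)(CC)CC)[C@@H](C(C)=C)CC[C@@]1(C)O | intermediate
24 | left methoxy hydroperoxide | COC(OC)C[C@H]1[C@](C)(CCCO[Si](CC)(CC)CC)[C@@H](C(C)(OC)OO)CC[C@@]1(C)O | intermediate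
25 | left C5 acetate | COC(OC)C[C@H]1[C@](C)(CCCO[Si](CC)(CC)CC)[C@@H](OC(C)=O)CC[C@@]1(C)O | intermediate
26 | left isopropenyl ether | COC(OC)C[C@H]1[C@](C)(CCCO[Si](CC)(CC)CC)[C@@H](OC(C)=C)CC[C@@]1(C)O | intermediate
27 | left aldehyde: C3 aldehyde, C5 isopropenyl ether, 8-OH axial | COC(OC)C[C@H]1[C@](C)(CCC=O)[C@@H](OC(C)=C)CC[C@@]1(C)O | intermediate
28 | left oxepanone: trans-fused 2,2-dimethyloxepan-3-one, 8-OH axial | COC(OC)C[C@H]1[C@]2(C)CCC(=O)C(C)(C)O[C@H]2CC[C@@]1(C)O | intermediate
29 | left acetoxy oxepanone: 8-acetate of 28 | COC(OC)C[C@H]1[C@]2(C)CCC(=O)C(C)(C)O[C@H]2CC[C@@]1(C)OC(C)=O | intermediate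
30 | left hydroxy oxepane: (3S)-alcohol, OH anti to the C10 methyl, 8-OAc axial | COC(OC)C[C@H]1[C@]2(C)CC[C@H](O)C(C)(C)O[C@H]2CC[C@@]1(C)OC(C)=O | intermediate
31 | left C12 aldehyde | O=CC[C@H]1[C@]2(C)CC[C@H](O)C(C)(C)O[C@H]2CC[C@@]1(C)OC(C)=O | intermediate
32 | left acid: C12 carboxylic acid, (3S)-OH, 8-OAc axial | OC(=O)C[C@H]1[C@]2(C)CC[C@H](O)C(C)(C)O[C@H]2CC[C@@]1(C)OC(C)=O | intermediate
33 | CNP0298533.1 | CC(=O)O[C@]1(C)CC[C@@H]2OC(C)(C)[C@@H](O)CC[C@@]2(C)[C@@H]1CC[C@H]1[C@]2(C)CCC(=O)C(C)(C)O[C@H]2CC[C@]1(C)OC(C)=O | target

**Step count and risks**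

Total step count: 27. Longest linear sequence: 15 steps (steps 1 to 14, then step 27).

Steps most likely to fail:

1. Step 11 (key step, proposed new method). The carbene may be diverted into acyloin or aldol self-condensation of the enolisable aldehyde, or traces of acid may hydrolyse the isopropenyl ether before the C–C bond forms. The fallback is known chemistry that closes the same bond as an alkene. From 14, Wittig methylenation (Ph3P=CH2) would give the diene F1. Ring-closing metathesis with the second-generation Grubbs catalyst RuCl2(=CHPh)(PCy3)(H2IMes) would close C3=C4 to the cyclic enol ether F2. Epoxidation with dimethyldioxirane and opening of the α-alkoxy epoxide at C4 with MeMgBr would give the hydroxy oxepane F3. Dess–Martin oxidation of F3 comes back to the route at 15.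

2. Step 22 (proposed new method). The same loss of the aldehyde to self-condensation or of the enol ether to hydrolysis may occur, here next to the more crowded axial C8 hydroxyl. The fallback sets out from 27: Wittig methylenation would give the left diene F4, ring-closing metathesis with the same ruthenium catalyst the left cyclic enol ether F5, and dimethyldioxirane followed by MeMgBr the left hydroxy oxepane F6. Dess–Martin oxidation of F6 comes back to the route at 28, so that C3 is still set by the catalyst in step 24.

3. Step 27. The two radicals may pair statistically into the symmetric dimers, or be oxidised further to cations (Hofer–Moest pathway) and lost to ethers and alkenes. The fallback moves the union from the anode surface to a metal centre. From 18 and 32, esterification with N-hydroxyphthalimide (diisopropylcarbodiimide, DMAP cat.) would give the redox-active ester F7 and the redox-active ester F8. A nickel-catalysed reductive doubly decarboxylative alkyl–alkyl coupling (NiCl2·6H2O, 2,2':6',2''-terpyridine, AgNO3, Mg anode, carbon cathode, NMP), with F8 in threefold excess, comes back to the route at 33.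

Further compounds
F1 | step 11 | right diene (C3=CH2 terminal alkene, C5 isopropenyl ether) | COC(OC)C[C@H]1[C@](C)(CCC=C)[C@@H](OC(C)=C)CC[C@]1(C)O
F2 | step 11 | right cyclic enol ether (C3=C4 in the seven-membered ring) | COC(OC)C[C@H]1[C@]2(C)CCC=C(C)O[C@H]2CC[C@]1(C)O
F3 | step 11 | right hydroxy oxepane (3-OH expected anti to the C10 methyl) | COC(OC)C[C@H]1[C@]2(C)CC[C@H](O)C(C)(C)O[C@H]2CC[C@]1(C)O
F4 | step 22 | left diene | COC(OC)C[C@H]1[C@](C)(CCC=C)[C@@H](OC(C)=C)CC[C@@]1(C)O
F5 | step 22 | left cyclic enol ether | COC(OC)C[C@H]1[C@]2(C)CCC=C(C)O[C@H]2CC[C@@]1(C)O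
F6 | step 22 | left hydroxy oxepane with free 8-OH (3-OH expected anti to the C10 methyl) | COC(OC)C[C@H]1[C@]2(C)CC[C@H](O)C(C)(C)O[C@H]2CC[C@@]1(C)O
F7 | step 27 | N-hydroxyphthalimide ester of 18 | O=C(ON1C(=O)c2ccccc2C1=O)C[C@H]1[C@]2(C)CCC(=O)C(C)(C)O[C@H]2CC[C@]1(C)OC(C)=O
F8 | step 27 | N-hydroxyphthalimide ester of 32 | O=C(ON1C(=O)c2ccccc2C1=O)C[C@H]1[C@]2(C)CC[C@H](O)C(C)(C)O[C@H]2CC[C@@]1(C)OC(C)=O
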